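A direct plan would start from ring B's carbons as a cyclopentanone, (S)-2,2-dimethyl-3-prenylcyclopentanone A1, made by a catalytic asymmetric prenyl conjugate addition and enolate methylation.
It would prenylate A1, build ring A on it with diketene (C-acylation, then aldol), O-methylate to the hydrindenone A2, and widen the five-membered ring by an oxidative 1,2-shift to the bicyclo[3.3.1]nonenedione A3.
C3 aroylation with a silyl-protected catechol acid chloride (to A4), bridgehead prenylation at C1 and hydrolysis would complete it.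
Weakest would be the ring expansion: a tertiary alkoxide would have to push the quaternary CMe2 carbon onto an iodanylated γ-carbon, a shift without precedent on so crowded a frame, competing with plain γ-methoxylation and elimination.
Next would be the diketene C-acylation: the C5 quaternary centre would rest only on the facial bias that one remote prenyl group gives a flat cyclopentanone enolate, and the ee of everything on an untried catalytic step.
Third would be the bridgehead lithiation and prenylation of A4: the most precious intermediate, now holding an electrophilic aryl ketone, would meet LiTMP at the hindered C–H next to CMe2.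
Three further steps would go into an aroyl chloride that serves one late C–C bond.

**Plan of the new route**
Numbering follows the target name: ring A is C1–C5 plus C9, ring B is C1, C8, C7, C6, C5, C9.
The retrosynthesis cuts C1–C8 first and C5–C6 second; this leaves ring A as an aromatic 2-aroylphloroglucinol and the rest of ring B (C6, C7, C8, both methyls, the C7 side chain) as one allylic C8 bromide.
The enabling feature is that C1 and C5 are the two nucleophilic ring carbons of a dearomatised acylphloroglucinol, and C8 is a tertiary carbon three atoms from C5, so a cation at C8 can be captured by C1.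
Ring A is thus present from the start as an arene; an enantioselective dearomative C-alkylation sets the C5 quaternary centre, and a proton-initiated cation–enol ether cyclisation closes ring B, joins the fully substituted carbons C1 and C8, and sets C1 and C7.
The aroyl group is on ring A before any C–C bond is made, and the side chains travel as acid-stable allyl groups that one cross-metathesis turns into prenyl; hence no ring expansion, no enolate acylation on a small ring, no bridgehead metalation and no late acylation arise.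

Key step: step 8

Assumption: the sense of asymmetric induction of the cinchona-derived ammonium salt in step 6 cannot be predicted with certainty for this nucleophile; which of the pseudoenantiomeric cinchoninium and cinchonidinium salts is needed would be established on the first run.

Step 1
Reactants: 1 3,4-dihydroxybenzoic acid (protocatechuic acid)
Product: 2 3,4-bis[(4-methylbenzenesulfonyl)oxy]benzoic acid
Conditions: TsCl (2.3 equiv), 2 M aq. NaOH, THF, 0 °C → rt, under Ar; then 2 M HCl
Reagents that add atoms: 4-methylbenzenesulfonyl chloride, Cc1ccc(cc1)S(Cl)(=O)=O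
Why: Schotten–Baumann O-sulfonylation of both phenols (the mixed carboxylic–sulfonic anhydride hydrolyses on work-up), giving aryl tosylates that should withstand AlCl3, cold aqueous hydroxide, formic acid and a ruthenium carbene and yet fall to hot hydroxide in the last step.

Step 2
Reactants: 2 3,4-bis[(4-methylbenzenesulfonyl)oxy]benzoic acid; 3 benzene-1,3,5-triol (phloroglucinol)
Product: 5 4-(2,4,6-trihydroxybenzoyl)-1,2-phenylene bis(4-methylbenzenesulfonate), via 3,4-bis(tosyloxy)benzoyl chloride 4 (not isolated)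
Conditions: (COCl)2, DMF (cat.), CH2Cl2, 0 °C → rt; evaporate; 3, AlCl3 (4 equiv), PhNO2, rt → 60 °C; ice/2 M HCl
Reagents that add atoms: none
Why: Vilsmeier-type acid chloride formation followed by Friedel–Crafts C-acylation of phloroglucinol, which stops at mono-acylation because the first acyl group deactivates the ring.

Step 3
Reactants: 5 4-(2,4,6-trihydroxybenzoyl)-1,2-phenylene bis(4-methylbenzenesulfonate); 6 3-bromoprop-1-ene (allyl bromide)
Product: 7 4-[2,4,6-trihydroxy-3,5-di(prop-2-en-1-yl)benzoyl]-1,2-phenylene bis(4-methylbenzenesulfonate)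
Conditions: 6 (2.1 equiv), 10% aq. KOH, 0 °C; then 1 M HCl
Reagents that add atoms: none
Why: C-Allylation of the acylphloroglucinol phenolate in water, where hydrogen bonding to oxygen favours attack through the two free ring carbons flanked by hydroxyl groups; the product is symmetric and has no stereocentre.

Step 4
Reactants: 8 but-2-yn-1-ol; 9 allylmagnesium bromide (Et2O solution)
Product: 11 3-methyl-2-(prop-2-en-1-yl)but-2-en-1-ol, via cyclic alkenylmagnesium alkoxide 10 (not isolated)
Conditions: 9 (3 equiv), Et2O, 0 °C → reflux; then CuI (10 mol %), MeI (excess), THF, 0 °C → rt; aq. NH4Cl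
Reagents that add atoms: iodomethane, CI
Why: Hydroxyl-directed anti-carbomagnesiation of a propargylic alkoxide (allylmagnesiation), which delivers the allyl group to C2 and leaves magnesium on C3 in the five-membered chelate 10, followed by copper-catalysed alkylation of the alkenylmagnesium with iodomethane; the alkene geometry is immaterial because C3 ends with two methyl groups.

Step 5
Reactants: 11 3-methyl-2-(prop-2-en-1-yl)but-2-en-1-ol
Product: 12 1-bromo-3-methyl-2-(prop-2-en-1-yl)but-2-ene
Conditions: PBr3 (0.4 equiv), pyridine (cat.), Et2O, −10 → 0 °C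
Reagents that add atoms: phosphorus tribromide, BrP(Br)Br
Why: SN2 bromination of a primary allylic alcohol with PBr3; the primary bromide with the tetrasubstituted alkene is also the thermodynamically preferred allylic isomer.

Step 6
Reactants: 7 4-[2,4,6-trihydroxy-3,5-di(prop-2-en-1-yl)benzoyl]-1,2-phenylene bis(4-methylbenzenesulfonate); 12 1-bromo-3-methyl-2-(prop-2-en-1-yl)but-2-ene
Product: 13 4-{[(5R)-2,4-dihydroxy-5-[3-methyl-2-(prop-2-en-1-yl)but-2-en-1-yl]-6-oxo-3,5-di(prop-2-en-1-yl)cyclohexa-1,3-dien-1-yl]carbonyl}-1,2-phenylene bis(4-methylbenzenesulfonate)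
Conditions: O-allyl-N-(9-anthracenylmethyl)cinchoninium or -cinchonidinium bromide (15 mol %; the pseudoenantiomer that gives the (5R) product), CsOH·H2O (3 equiv), 12 (1.2 equiv), toluene/CH2Cl2 (4:1), 4 Å MS, −50 → −30 °C; then 1 M HCl
Reagents that add atoms: none
Why: Proposed new method: under solid–liquid phase-transfer conditions the caesium phenolate of 7 should enter the organic phase only as a tight ion pair with the chiral ammonium cation, which must shield one of the two enantiotopic faces of each allyl-bearing ring carbon (future C1 and C5) so that SN2 attack of the other face on the primary allylic bromide 12 creates the C5 quaternary centre (R in 13) by desymmetrisation, with C- over O-alkylation favoured by the soft allylic electrophile and the non-polar medium and with the vinylogous acid 13 too weakly nucleophilic to react again; the closest known reaction types are the cinchona ammonium salt/CsOH-mediated enantioselective alkylative dearomatisation of 3,5-diprenylated acylphloroglucinols with enal Michael acceptors and the asymmetric phase-transfer allylation of glycine-imine enolates with allylic bromides.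

Step 7
Reactants: 13 4-{[(5R)-2,4-dihydroxy-5-[3-methyl-2-(prop-2-en-1-yl)but-2-en-1-yl]-6-oxo-3,5-di(prop-2-en-1-yl)cyclohexa-1,3-dien-1-yl]carbonyl}-1,2-phenylene bis(4-methylbenzenesulfonate)
Product: 14 4-{[(5R)-2-hydroxy-4-methoxy-5-[3-methyl-2-(prop-2-en-1-yl)but-2-en-1-yl]-6-oxo-3,5-di(prop-2-en-1-yl)cyclohexa-1,3-dien-1-yl]carbonyl}-1,2-phenylene bis(4-methylbenzenesulfonate)
Conditions: TMSCHN2 (1.5 equiv), MeOH/toluene (1:3), 0 °C
Reagents that add atoms: (trimethylsilyl)diazomethane, C[Si](C)(C)C=[N+]=[N-]
Why: O-Methylation of a vinylogous acid with a diazoalkane, which should take the free, most acidic enol hydroxyl (O9) and leave the hydroxyl chelated to the aroyl carbonyl; methylation at O2 instead would also place C1 at the β-carbon of an enol ether, so the regiochemistry is not critical, and C5 is untouched.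

Step 8
Reactants: 14 4-{[(5R)-2-hydroxy-4-methoxy-5-[3-methyl-2-(prop-2-en-1-yl)but-2-en-1-yl]-6-oxo-3,5-di(prop-2-en-1-yl)cyclohexa-1,3-dien-1-yl]carbonyl}-1,2-phenylene bis(4-methylbenzenesulfonate)
Product: 15 4-{[(1S,5S,7R)-4-hydroxy-8,8-dimethyl-2,9-dioxo-1,5,7-tri(prop-2-en-1-yl)bicyclo[3.3.1]non-3-en-3-yl]carbonyl}-1,2-phenylene bis(4-methylbenzenesulfonate)
Conditions: HCO2H (98%, 0.02 M), 23 → 40 °C; evaporate (toluene azeotrope)
Reagents that add atoms: none
Why: Formic acid should protonate the tetrasubstituted C7=C8 alkene reversibly (the monosubstituted allyl groups are not protonated under these conditions), at C7 to give the tertiary C8 cation, which is attacked by C1, the β-carbon of the C9 methyl enol ether; the C9 oxocarbenium ion then loses its methyl group to formate and leaves the bridging ketone and the free enolised triketone. The closest known reaction type is the formic-acid-mediated biomimetic cation–enol ether cyclisation of dearomatised acylphloroglucinols to bicyclo[3.3.1]nonane-2,4,9-triones, itself a cation–olefin cyclisation terminated by an enol ether. Ring B closes in a 6-(enolendo) mode that is 6-endo-trig with respect to the protonated alkene, through a chair in which C6–C7–C8 lies over one face of the flat ring A, whereas attack of C1 on the alternative C7 cation would be a 5-(enolendo)-exo closure, disfavoured stereoelectronically and by the more crowded cationic carbon. C1 is fixed by C5, because the chain can reach only the face of ring A that it occupies, and C7, which is not a stereocentre before the step, arises by reversible protonation, so both C7-epimeric cations equilibrate through the alkene and the product comes from the chair in which the allyl group points outward (exo, equatorial on ring B) and not into ring A (Curtin–Hammett control). The step needs C- over O-alkylation and C1 over C3 attack: capture of the cation by O4 or O9 gives tert-alkyl vinylogous esters or oxonium ions that re-ionise in formic acid as tert-butyl esters do, whereas C–C bond formation is irreversible, and C3 is the chelated, aroyl-substituted central carbon of the triketone and far less nucleophilic than the enol ether carbon C1.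

Step 9
Reactants: 15 4-{[(1S,5S,7R)-4-hydroxy-8,8-dimethyl-2,9-dioxo-1,5,7-tri(prop-2-en-1-yl)bicyclo[3.3.1]non-3-en-3-yl]carbonyl}-1,2-phenylene bis(4-methylbenzenesulfonate); 16 2-methylbut-2-ene
Product: 17 4-{[(1S,5S,7R)-4-hydroxy-8,8-dimethyl-1,5,7-tris(3-methylbut-2-en-1-yl)-2,9-dioxobicyclo[3.3.1]non-3-en-3-yl]carbonyl}-1,2-phenylene bis(4-methylbenzenesulfonate)
Conditions: 16 (60 equiv, co-solvent), second-generation Grubbs catalyst RuCl2(H2IMes)(PCy3)(=CHPh) (2 × 5 mol %), CH2Cl2, 40 °C (sealed tube)
Reagents that add atoms: 2-methylbut-2-ene, CC=C(C)C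
Why: Threefold olefin cross-metathesis with a large excess of a trisubstituted partner, the established way to turn C-allyl into prenyl groups on bicyclo[3.3.1]nonane-trione cores, in which each of the three allyl groups takes one isopropylidene unit from its own molecule of 16 and gives up its CH2 terminus as propene, so that three molecules of 16 are consumed in all (16 therefore stands both as reactant and as atom-adding reagent); aryl sulfonates and the hydrogen-bonded enol should be tolerated and no stereocentre is touched.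

Step 10
Reactants: 17 4-{[(1S,5S,7R)-4-hydroxy-8,8-dimethyl-1,5,7-tris(3-methylbut-2-en-1-yl)-2,9-dioxobicyclo[3.3.1]non-3-en-3-yl]carbonyl}-1,2-phenylene bis(4-methylbenzenesulfonate)
Product: 18 aristophenone A
Conditions: KOH (2 M aq., 10 equiv), 1,4-dioxane (degassed), 90 °C; then 1 M HCl, 0 °C
Reagents that add atoms: none
Why: Hydroxide attack at sulfur should cleave both aryl sulfonate esters (S–O cleavage) while the triketone is protected as its delocalised enolate and exclusion of oxygen protects the catecholate; C1 and C5 are quaternary and C7 is unactivated, so nothing can epimerise.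

**Compound list**
1 | 3,4-dihydroxybenzoic acid (protocatechuic acid) | O=C(O)c1ccc(O)c(O)c1 | starting material
2 | 3,4-bis[(4-methylbenzenesulfonyl)oxy]benzoic acid | O=C(O)c1ccc(OS(=O)(=O)c2ccc(C)cc2)c(OS(=O)(=O)c2ccc(C)cc2)c1 | intermediate
3 | benzene-1,3,5-triol (phloroglucinol) | Oc1cc(O)cc(O)c1 | starting material
4 | 3,4-bis[(4-methylbenzenesulfonyl)oxy]benzoyl chloride | O=C(Cl)c1ccc(OS(=O)(=O)c2ccc(C)cc2)c(OS(=O)(=O)c2ccc(C)cc2)c1 | intermediate (not isolated)
5 | 4-(2,4,6-trihydroxybenzoyl)-1,2-phenylene bis(4-methylbenzenesulfonate) | O=C(c1c(O)cc(O)cc1O)c1ccc(OS(=O)(=O)c2ccc(C)cc2)c(OS(=O)(=O)c2ccc(C)cc2)c1 | intermediate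
6 | 3-bromoprop-1-ene (allyl bromide) | C=CCBr | starting material
7 | 4-[2,4,6-trihydroxy-3,5-di(prop-2-en-1-yl)benzoyl]-1,2-phenylene bis(4-methylbenzenesulfonate) | O=C(c1c(O)c(CC=C)c(O)c(CC=C)c1O)c1ccc(OS(=O)(=O)c2ccc(C)cc2)c(OS(=O)(=O)c2ccc(C)cc2)c1 | intermediate
8 | but-2-yn-1-ol | CC#CCO | starting material
9 | allylmagnesium bromide (prop-2-en-1-ylmagnesium bromide, Et2O solution) | C=CC[Mg]Br | starting material
10 | 3-methyl-4-(prop-2-en-1-yl)-2,5-dihydro-1,2-oxamagnesole (cyclic alkenylmagnesium alkoxide; allyl on C2 and Mg on C3 of the former butynol, anti) | CC1=C(CC=C)CO[Mg]1 | intermediate (not isolated)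
11 | 3-methyl-2-(prop-2-en-1-yl)but-2-en-1-ol | OCC(CC=C)=C(C)C | intermediate
12 | 1-bromo-3-methyl-2-(prop-2-en-1-yl)but-2-ene | BrCC(CC=C)=C(C)C | intermediate
13 | 4-{[(5R)-2,4-dihydroxy-5-[3-methyl-2-(prop-2-en-1-yl)but-2-en-1-yl]-6-oxo-3,5-di(prop-2-en-1-yl)cyclohexa-1,3-dien-1-yl]carbonyl}-1,2-phenylene bis(4-methylbenzenesulfonate) (dearomatised triketone; the quaternary carbon is C5 of the future core) | C=CC[C@]1(CC(CC=C)=C(C)C)C(=O)C(C(=O)c2ccc(OS(=O)(=O)c3ccc(C)cc3)c(OS(=O)(=O)c3ccc(C)cc3)c2)=C(O)C(CC=C)=C1O | intermediate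
14 | 4-{[(5R)-2-hydroxy-4-methoxy-5-[3-methyl-2-(prop-2-en-1-yl)but-2-en-1-yl]-6-oxo-3,5-di(prop-2-en-1-yl)cyclohexa-1,3-dien-1-yl]carbonyl}-1,2-phenylene bis(4-methylbenzenesulfonate) (methyl enol ether at O9 of the future core) | C=CC[C@]1(CC(CC=C)=C(C)C)C(=O)C(C(=O)c2ccc(OS(=O)(=O)c3ccc(C)cc3)c(OS(=O)(=O)c3ccc(C)cc3)c2)=C(O)C(CC=C)=C1OC | intermediate
15 | 4-{[(1S,5S,7R)-4-hydroxy-8,8-dimethyl-2,9-dioxo-1,5,7-tri(prop-2-en-1-yl)bicyclo[3.3.1]non-3-en-3-yl]carbonyl}-1,2-phenylene bis(4-methylbenzenesulfonate) (C7 allyl exo) | C=CC[C@@H]1C[C@]2(CC=C)C(=O)[C@@](CC=C)(C(=O)C(C(=O)c3ccc(OS(=O)(=O)c4ccc(C)cc4)c(OS(=O)(=O)c4ccc(C)cc4)c3)=C2O)C1(C)C | intermediate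
16 | 2-methylbut-2-ene | CC=C(C)C | starting material
17 | 4-{[(1S,5S,7R)-4-hydroxy-8,8-dimethyl-1,5,7-tris(3-methylbut-2-en-1-yl)-2,9-dioxobicyclo[3.3.1]non-3-en-3-yl]carbonyl}-1,2-phenylene bis(4-methylbenzenesulfonate) | CC(C)=CC[C@@H]1C[C@]2(CC=C(C)C)C(=O)[C@@](CC=C(C)C)(C(=O)C(C(=O)c3ccc(OS(=O)(=O)c4ccc(C)cc4)c(OS(=O)(=O)c4ccc(C)cc4)c3)=C2O)C1(C)C | intermediate
18 | aristophenone A, (1S,5S,7R)-3-(3,4-dihydroxybenzoyl)-4-hydroxy-8,8-dimethyl-1,5,7-tris(3-methylbut-2-en-1-yl)bicyclo[3.3.1]non-3-ene-2,9-dione | CC(C)=CC[C@@H]1C[C@]2(CC=C(C)C)C(=O)[C@@](CC=C(C)C)(C(=O)C(C(=O)c3ccc(O)c(O)c3)=C2O)C1(C)C | target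

**Step count and risks**
Total: 10 steps. Longest linear sequence: 8 steps (1, 2, 3, 6, 7, 8, 9, 10); steps 4 and 5 make the C8 bromide.

Steps most likely to fail:

Step 6 (labelled). The chiral ion pair may discriminate poorly between the two enantiotopic faces of each allyl-bearing ring carbon, so that the ee is low, and O-alkylation may compete. The fallback uses known chemistry, sets out from 7 and 12, and returns at 13. Racemic C-alkylation under the aqueous KOH conditions of step 3 would give the racemic dearomatised triketone F1. Acylation of its free enol hydroxyl with (1R,2S,5R)-menthyl chloroformate (Et3N, CH2Cl2, 0 °C) would give two diastereomeric enol carbonates. The (R)-configured menthyl carbonate F2 would be separated by chromatography or crystallisation and cleaved with K2CO3 in MeOH at 0 °C to rejoin the route at 13.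

Step 8 (key). The cation may be intercepted irreversibly at oxygen, the C5 side chain may be lost as an allyl cation with re-aromatisation (which would also erode the ee), or the ring may close through the C7 cation. The fallback closes ring B under basic instead of acidic conditions by a double-Michael alkylative dearomatisation–annulation; it sets out from 7 and returns at 15. Diethyl 2-(propan-2-ylidene)malonate would be reduced with DIBAL-H to 2-(propan-2-ylidene)propane-1,3-diol F3, mono-acetylated (Ac2O, pyridine) to 2-(hydroxymethyl)-3-methylbut-2-en-1-yl acetate F4 and oxidised with MnO2 to 2-(acetoxymethyl)-3-methylbut-2-enal F5. With the ammonium salt (here whichever pseudoenantiomer delivers F6) and CsOH·H2O of step 6, 7 and this enal should give the bicyclic 7-exo aldehyde F6 by conjugate addition with loss of acetate and a second, intramolecular conjugate addition; the formyl group equilibrates to the exo position. TMSCHN2 would give the methyl enol ether aldehyde F7, vinylmagnesium bromide (THF, −78 °C) the allylic alcohol F8, and Ac2O/DMAP the allylic acetate F9. Pd(PPh3)4/HCO2NH4 (formate reduction, hydride to the more substituted allyl terminus) would then give the C7-allyl methyl enol ether F10. LiCl in DMSO at 120 °C would remove the enol methyl group and rejoin the route at 15.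

Step 4. The carbomagnesiation of the internal alkyne may stop short, or the hindered alkenylmagnesium chelate may resist methylation and be protonated on work-up. The fallback sets out from 8 and returns at 11: allylmagnesiation as in step 4, then iodinolysis (I2, THF, −78 °C), would give (Z)-3-iodo-2-(prop-2-en-1-yl)but-2-en-1-ol F11, and a Negishi coupling (MeZnCl, Pd(PPh3)4, THF, 50 °C) would install the methyl group.

**Further compounds**
F1 | step 6 | racemic 4-{[2,4-dihydroxy-5-[3-methyl-2-(prop-2-en-1-yl)but-2-en-1-yl]-6-oxo-3,5-di(prop-2-en-1-yl)cyclohexa-1,3-dien-1-yl]carbonyl}-1,2-phenylene bis(4-methylbenzenesulfonate) | C=CCC1(CC(CC=C)=C(C)C)C(=O)C(C(=O)c2ccc(OS(=O)(=O)c3ccc(C)cc3)c(OS(=O)(=O)c3ccc(C)cc3)c2)=C(O)C(CC=C)=C1O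
F2 | step 6 | (5R)-enol (1R,2S,5R)-menthyl carbonate of 13 (carbonate on the enol oxygen next to the quaternary carbon) | C=CC[C@]1(CC(CC=C)=C(C)C)C(=O)C(C(=O)c2ccc(OS(=O)(=O)c3ccc(C)cc3)c(OS(=O)(=O)c3ccc(C)cc3)c2)=C(O)C(CC=C)=C1OC(=O)O[C@@H]1C[C@H](C)CC[C@H]1C(C)C
F3 | step 8 | 2-(propan-2-ylidene)propane-1,3-diol | CC(C)=C(CO)CO
F4 | step 8 | 2-(hydroxymethyl)-3-methylbut-2-en-1-yl acetate | CC(=O)OCC(CO)=C(C)C
F5 | step 8 | 2-(acetoxymethyl)-3-methylbut-2-enal | CC(=O)OCC(C=O)=C(C)C
F6 | step 8 | 4-{[(1S,5S,7R)-7-formyl-4-hydroxy-8,8-dimethyl-2,9-dioxo-1,5-di(prop-2-en-1-yl)bicyclo[3.3.1]non-3-en-3-yl]carbonyl}-1,2-phenylene bis(4-methylbenzenesulfonate) (7-exo aldehyde) | O=C[C@@H]1C[C@]2(CC=C)C(=O)[C@@](CC=C)(C(=O)C(C(=O)c3ccc(OS(=O)(=O)c4ccc(C)cc4)c(OS(=O)(=O)c4ccc(C)cc4)c3)=C2O)C1(C)C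
F7 | step 8 | 4-{[(1S,5S,7R)-7-formyl-4-methoxy-8,8-dimethyl-2,9-dioxo-1,5-di(prop-2-en-1-yl)bicyclo[3.3.1]non-3-en-3-yl]carbonyl}-1,2-phenylene bis(4-methylbenzenesulfonate) | O=C[C@@H]1C[C@]2(CC=C)C(=O)[C@@](CC=C)(C(=O)C(C(=O)c3ccc(OS(=O)(=O)c4ccc(C)cc4)c(OS(=O)(=O)c4ccc(C)cc4)c3)=C2OC)C1(C)C
F8 | step 8 | 4-{[(1S,5S,7R)-7-(1-hydroxyprop-2-en-1-yl)-4-methoxy-8,8-dimethyl-2,9-dioxo-1,5-di(prop-2-en-1-yl)bicyclo[3.3.1]non-3-en-3-yl]carbonyl}-1,2-phenylene bis(4-methylbenzenesulfonate) (carbinol epimers) | C=CC(O)[C@@H]1C[C@]2(CC=C)C(=O)[C@@](CC=C)(C(=O)C(C(=O)c3ccc(OS(=O)(=O)c4ccc(C)cc4)c(OS(=O)(=O)c4ccc(C)cc4)c3)=C2OC)C1(C)C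
F9 | step 8 | 1-[(1S,5S,7R)-3-{3,4-bis[(4-methylbenzenesulfonyl)oxy]benzoyl}-4-methoxy-8,8-dimethyl-2,9-dioxo-1,5-di(prop-2-en-1-yl)bicyclo[3.3.1]non-3-en-7-yl]prop-2-en-1-yl acetate (carbinol epimers) | C=CC(OC(C)=O)[C@@H]1C[C@]2(CC=C)C(=O)[C@@](CC=C)(C(=O)C(C(=O)c3ccc(OS(=O)(=O)c4ccc(C)cc4)c(OS(=O)(=O)c4ccc(C)cc4)c3)=C2OC)C1(C)C
F10 | step 8 | 4-{[(1S,5S,7R)-4-methoxy-8,8-dimethyl-2,9-dioxo-1,5,7-tri(prop-2-en-1-yl)bicyclo[3.3.1]non-3-en-3-yl]carbonyl}-1,2-phenylene bis(4-methylbenzenesulfonate) | C=CC[C@@H]1C[C@]2(CC=C)C(=O)[C@@](CC=C)(C(=O)C(C(=O)c3ccc(OS(=O)(=O)c4ccc(C)cc4)c(OS(=O)(=O)c4ccc(C)cc4)c3)=C2OC)C1(C)C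
F11 | step 4 | (Z)-3-iodo-2-(prop-2-en-1-yl)but-2-en-1-ol | OC/C(CC=C)=C(\I)C
A1 | direct plan | (S)-2,2-dimethyl-3-(3-methylbut-2-en-1-yl)cyclopentan-1-one | CC(C)=CC[C@@H]1CCC(=O)C1(C)C
A2 | direct plan | (2R,3aR,7aR)-7a-hydroxy-6-methoxy-1,1-dimethyl-2,3a-bis(3-methylbut-2-en-1-yl)-1,2,3,3a,7,7a-hexahydro-4H-inden-4-one | CC(C)=CC[C@@H]1C[C@]2(CC=C(C)C)[C@@](O)(CC(OC)=CC2=O)C1(C)C
A3 | direct plan | (1R,5S,7R)-2-methoxy-8,8-dimethyl-5,7-bis(3-methylbut-2-en-1-yl)bicyclo[3.3.1]non-2-ene-4,9-dione | CC(C)=CC[C@@H]1C[C@]2(CC=C(C)C)C(=O)[C@@H](C(OC)=CC2=O)C1(C)C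
A4 | direct plan | (1R,5R,7R)-3-{3,4-bis[(tert-butyldimethylsilyl)oxy]benzoyl}-2-methoxy-8,8-dimethyl-5,7-bis(3-methylbut-2-en-1-yl)bicyclo[3.3.1]non-2-ene-4,9-dione | CC(C)=CC[C@@H]1C[C@]2(CC=C(C)C)C(=O)[C@@H](C(OC)=C(C(=O)c3ccc(O[Si](C)(C)C(C)(C)C)c(O[Si](C)(C)C(C)(C)C)c3)C2=O)C1(C)C
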